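Ring C of the flavonol is disconnected at C4–C4a. This leads back to a 3-aryloxy-2-(benzyloxy)cinnamic acid whose aryl vinyl ether already contains the O1–C2 bond. Activation of the carboxyl group lets it acylate ring A, so one operation closes the pyranone and delivers the complete, fully oxygenated flavone core. The step exploits C4a of ring A: it lies ortho to O1 and to the C5 methoxy group, para to the C7 methoxy group, and is the only unsubstituted carbon next to C8a. The precursor already carries the C8 butyrate of the target, meta to C4a, so a single deprotection follows ring closure.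

Key step: step 8

Assumption: the tetrasubstituted alkenes of steps 3 to 8 are drawn as the E isomers (carboxyl carbon cis to chlorine or to the aryloxy oxygen). Any Z isomer is carried along, because only the geometry reached under the acidic conditions of step 8 matters.

Step 1
Reactants: 1 tert-butyl bromoacetate; 2 benzyl alcohol
Product: 3 tert-butyl 2-(benzyloxy)acetate
Conditions: NaH, THF, 0 °C; then 1, Bu4NI (cat.), 0 °C to rt
Reagents that add atoms: none
Why: Williamson ether synthesis in which sodium benzyloxide displaces the primary α-bromide by SN2, while the bulky tert-butyl ester resists transesterification.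

Step 2
Reactants: 3 tert-butyl 2-(benzyloxy)acetate; 4 benzoyl chloride
Product: 5 tert-butyl 2-(benzyloxy)-3-oxo-3-phenylpropanoate (racemic)
Conditions: LiN(SiMe3)2 (2.2 equiv), THF, −78 °C; 4 (1.0 equiv), −78 °C; AcOH quench
Reagents that add atoms: none
Why: Crossed Claisen-type C-acylation of the lithium ester enolate with a non-enolisable acid chloride, in which the second equivalent of base stores the more acidic β-keto ester as its enolate so that it is not acylated again; the new stereocentre is racemic and disappears in step 3.

Step 3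
Reactants: 5 tert-butyl 2-(benzyloxy)-3-oxo-3-phenylpropanoate
Product: 6 tert-butyl (E)-2-(benzyloxy)-3-chloro-3-phenylprop-2-enoate
Conditions: Ph3PCl2, Et3N, CH2Cl2, 0 °C to reflux
Reagents that add atoms: dichlorotriphenylphosphorane, ClP(Cl)(c1ccccc1)(c1ccccc1)c1ccccc1
Why: Deoxychlorination of a 1,3-dicarbonyl compound with a triphenylphosphine dihalide, in which the enolate oxygen becomes an oxyphosphonium leaving group that chloride replaces by addition–elimination under amine-buffered conditions that spare the tert-butyl ester and the benzyl ether, the chelated enol geometry favouring chlorine cis to the ester.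

Step 4
Reactants: 6 tert-butyl (E)-2-(benzyloxy)-3-chloro-3-phenylprop-2-enoate; 7 2-hydroxy-4,6-dimethoxybenzaldehyde
Product: 8 tert-butyl (E)-2-(benzyloxy)-3-(2-formyl-3,5-dimethoxyphenoxy)-3-phenylprop-2-enoate
Conditions: Cs2CO3, DMF, 80 °C
Reagents that add atoms: none
Why: Nucleophilic vinylic substitution (addition–elimination) of a β-chloroacrylate by a phenoxide, the classical entry to β-aryloxyacrylates, in which the fully substituted α-carbon rules out a follow-up aldol condensation with the ortho formyl group, and that formyl group marks the ring carbon that becomes C8.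

Step 5
Reactants: 8 tert-butyl (E)-2-(benzyloxy)-3-(2-formyl-3,5-dimethoxyphenoxy)-3-phenylprop-2-enoate
Product: 10 tert-butyl (E)-2-(benzyloxy)-3-(2-hydroxy-3,5-dimethoxyphenoxy)-3-phenylprop-2-enoate, via aryl formate 9 (not isolated)
Conditions: mCPBA, CH2Cl2, 0 °C to rt; crude formate, Et3N (cat.), MeOH, 0 °C
Reagents that add atoms: mCPBA, O=C(OO)c1cccc(Cl)c1
Why: Baeyer–Villiger oxidation with a Dakin-type outcome, in which the aryl group with two ortho and one para oxygen donors migrates far faster than hydride, the ester-conjugated tetrasubstituted alkene resembles the peracid-inert C2–C3 bond of a 3-alkoxyflavone, and the very labile formate is removed by cold amine-catalysed methanolysis so that the free phenol should not add to the acrylate β-carbon.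

Step 6
Reactants: 10 tert-butyl (E)-2-(benzyloxy)-3-(2-hydroxy-3,5-dimethoxyphenoxy)-3-phenylprop-2-enoate; 11 butanoic anhydride
Product: 12 tert-butyl (E)-2-(benzyloxy)-3-[2-(butanoyloxy)-3,5-dimethoxyphenoxy]-3-phenylprop-2-enoate
Conditions: pyridine, DMAP (cat.), CH2Cl2, 0 °C to rt
Reagents that add atoms: none
Why: DMAP-catalysed O-acylation of the only free hydroxyl group, which installs the C8 ester of the target early so that it doubles as the protecting group of this oxygen and no strong base ever meets the ortho-hydroxyaryl vinyl ether.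

Step 7
Reactants: 12 tert-butyl (E)-2-(benzyloxy)-3-[2-(butanoyloxy)-3,5-dimethoxyphenoxy]-3-phenylprop-2-enoate
Product: 13 (E)-2-(benzyloxy)-3-[2-(butanoyloxy)-3,5-dimethoxyphenoxy]-3-phenylprop-2-enoic acid
Conditions: TFA, CH2Cl2, 0 °C to rt; evaporation with toluene
Reagents that add atoms: none
Why: Acidolysis of the tert-butyl ester (E1 loss of isobutene) frees the carboxyl group without hydroxide, so neither the aryl butyrate nor the β-aryloxy group, both open to nucleophilic attack, is endangered, and anhydrous acid cannot hydrolyse the vinyl ether.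

Step 8
Reactants: 13 (E)-2-(benzyloxy)-3-[2-(butanoyloxy)-3,5-dimethoxyphenoxy]-3-phenylprop-2-enoic acid
Product: 15 3-(benzyloxy)-5,7-dimethoxy-4-oxo-2-phenyl-4H-chromen-8-yl butanoate, via mixed trifluoroacetic anhydride 14 (not isolated)
Conditions: (CF3CO)2O, TFA (co-solvent), CH2Cl2 (dilute), 0 °C to rt
Reagents that add atoms: none
Why: (CF3CO)2O turns the acid into mixed anhydride 14, whose activated carbonyl carbon (or the acylium ion derived from it) is attacked by C4a of ring A, and loss of the proton from the arenium ion restores aromaticity and gives the pyranone. The closest known reaction type is the intramolecular Friedel–Crafts acylation that converts β-aryloxycinnamic acids into flavones. Ring C closes in a 6-exo-trig mode at the acyl carbon, with the aryl vinyl ether O1–C2 as the preformed tether. No stereocentre is created. Regioselectivity between the two free carbons of ring A is secured by the tether, because only C4a is ortho to O1, and this carbon is further activated by the ortho C5 and para C7 methoxy groups while the C8 butyrate, being meta, withdraws only inductively. The carboxyl group must also stand cis to the aryloxy oxygen, which the E isomer provides and the Z isomer should reach through reversible protonation of the push-pull alkene at the future C3 in TFA, and the mild anhydride activation should leave the two unactivated phenyl rings, the benzyl enol ether and the aryl ester untouched.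

Step 9
Reactants: 15 3-(benzyloxy)-5,7-dimethoxy-4-oxo-2-phenyl-4H-chromen-8-yl butanoate
Product: 16 3,5-dihydroxy-7-methoxy-4-oxo-2-phenyl-4H-chromen-8-yl butanoate (target)
Conditions: BCl3, C6HMe5, CH2Cl2, −78 to 0 °C; then ice-cold dilute aq. HCl
Reagents that add atoms: none
Why: Chelation-directed Lewis acid ether cleavage, in which BCl3 bound to the C4 carbonyl oxygen dealkylates only the two flanking ethers (C5 methyl and C3 benzyl), pentamethylbenzene traps the benzyl cation before it can attack C6, and the unchelated C7 methyl ether and the aryl ester should survive at or below 0 °C.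

Compound list
1 | tert-butyl bromoacetate | CC(C)(C)OC(=O)CBr | starting material
2 | benzyl alcohol | OCc1ccccc1 | starting material
3 | tert-butyl 2-(benzyloxy)acetate | CC(C)(C)OC(=O)COCc1ccccc1 | intermediate
4 | benzoyl chloride | O=C(Cl)c1ccccc1 | starting material
5 | tert-butyl 2-(benzyloxy)-3-oxo-3-phenylpropanoate (racemic) | CC(C)(C)OC(=O)C(OCc1ccccc1)C(=O)c1ccccc1 | intermediate
6 | tert-butyl (E)-2-(benzyloxy)-3-chloro-3-phenylprop-2-enoate | CC(C)(C)OC(=O)/C(OCc1ccccc1)=C(\Cl)c1ccccc1 | intermediate
7 | 2-hydroxy-4,6-dimethoxybenzaldehyde | COc1cc(O)c(C=O)c(OC)c1 | starting material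
8 | tert-butyl (E)-2-(benzyloxy)-3-(2-formyl-3,5-dimethoxyphenoxy)-3-phenylprop-2-enoate | CC(C)(C)OC(=O)/C(OCc1ccccc1)=C(\Oc1cc(OC)cc(OC)c1C=O)c1ccccc1 | intermediate
9 | tert-butyl (E)-2-(benzyloxy)-3-[2-(formyloxy)-3,5-dimethoxyphenoxy]-3-phenylprop-2-enoate | CC(C)(C)OC(=O)/C(OCc1ccccc1)=C(\Oc1cc(OC)cc(OC)c1OC=O)c1ccccc1 | intermediate
10 | tert-butyl (E)-2-(benzyloxy)-3-(2-hydroxy-3,5-dimethoxyphenoxy)-3-phenylprop-2-enoate | CC(C)(C)OC(=O)/C(OCc1ccccc1)=C(\Oc1cc(OC)cc(OC)c1O)c1ccccc1 | intermediate
11 | butanoic anhydride | CCCC(=O)OC(=O)CCC | starting material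
12 | tert-butyl (E)-2-(benzyloxy)-3-[2-(butanoyloxy)-3,5-dimethoxyphenoxy]-3-phenylprop-2-enoate | CC(C)(C)OC(=O)/C(OCc1ccccc1)=C(\Oc1cc(OC)cc(OC)c1OC(=O)CCC)c1ccccc1 | intermediate
13 | (E)-2-(benzyloxy)-3-[2-(butanoyloxy)-3,5-dimethoxyphenoxy]-3-phenylprop-2-enoic acid | OC(=O)/C(OCc1ccccc1)=C(\Oc1cc(OC)cc(OC)c1OC(=O)CCC)c1ccccc1 | intermediate
14 | (E)-2-(benzyloxy)-3-[2-(butanoyloxy)-3,5-dimethoxyphenoxy]-3-phenylprop-2-enoic trifluoroacetic anhydride | O=C(OC(=O)C(F)(F)F)/C(OCc1ccccc1)=C(\Oc1cc(OC)cc(OC)c1OC(=O)CCC)c1ccccc1 | intermediate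
15 | 3-(benzyloxy)-5,7-dimethoxy-4-oxo-2-phenyl-4H-chromen-8-yl butanoate | CCCC(=O)Oc1c(OC)cc(OC)c2c(=O)c(OCc3ccccc3)c(-c3ccccc3)oc12 | intermediate
16 | 3,5-dihydroxy-7-methoxy-4-oxo-2-phenyl-4H-chromen-8-yl butanoate | CCCC(=O)Oc1c(OC)cc(O)c2c(=O)c(O)c(-c3ccccc3)oc12 | target

Total step count: 9. Longest linear sequence: 9 steps (1 to 16).

Steps most likely to fail

Step 4. The formyl-stabilised phenoxide is a weak nucleophile. The β-carbon is crowded and made less electrophilic by the α-benzyloxy donor. Addition may therefore be so slow that decomposition on prolonged heating overtakes substitution. The fallback replaces the uncatalysed addition–elimination by a metal-catalysed C–O coupling and also bypasses step 3. Setting out from 5, NaH and PhNTf2 in THF should give tert-butyl (E)-2-(benzyloxy)-3-phenyl-3-{[(trifluoromethyl)sulfonyl]oxy}prop-2-enoate F1. This is coupled with phenol 7 using Pd2(dba)3, 2-(di-tert-butylphosphino)biphenyl and K3PO4 in toluene. Zerovalent palladium inserts into the vinyl C–O bond and reductive elimination forms the aryl vinyl ether. The sequence comes back to the route at 8.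

Step 8. Ring closure on the ester-bearing ring may be slow. Exchange or loss of the butyryl group and breakdown of the acid-sensitive vinyl ether could then compete with acylation. The fallback carries the C8 oxygen through the cyclisation as a more electron-releasing ether and acylates afterwards.
- Setting out from 10, allyl bromide and K2CO3 in acetone should give tert-butyl (E)-3-[2-(allyloxy)-3,5-dimethoxyphenoxy]-2-(benzyloxy)-3-phenylprop-2-enoate F2.
- TFA in CH2Cl2 frees (E)-3-[2-(allyloxy)-3,5-dimethoxyphenoxy]-2-(benzyloxy)-3-phenylprop-2-enoic acid F3.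
- (CF3CO)2O in CH2Cl2 closes ring C to 8-(allyloxy)-3-(benzyloxy)-5,7-dimethoxy-2-phenyl-4H-chromen-4-one F4.
- Pd(PPh3)4 and morpholine in THF remove the allyl group to give 3-(benzyloxy)-8-hydroxy-5,7-dimethoxy-2-phenyl-4H-chromen-4-one F5.
- Acylation with 11, pyridine and catalytic DMAP comes back to the route at 15.

Step 9. Once boron is tied up at O3 and the C4 carbonyl oxygen, cleavage of the C5 methyl ether may stall. The warming then needed would expose the aryl ester to acyl cleavage. The fallback splits the double deprotection into two orthogonal operations. Setting out from 15, MgI2·OEt2 in toluene/Et2O with gentle heating should remove only the methyl group next to the carbonyl by chelation, giving 3-(benzyloxy)-5-hydroxy-7-methoxy-4-oxo-2-phenyl-4H-chromen-8-yl butanoate F6. Any loss of the benzyl group at this stage leads directly to the target and is harmless. Neutral hydrogenolysis (H2, Pd/C, EtOAc, rt) then removes the benzyl group and arrives at 16.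

Further compounds
F1 | step 4 | tert-butyl (E)-2-(benzyloxy)-3-phenyl-3-{[(trifluoromethyl)sulfonyl]oxy}prop-2-enoate | CC(C)(C)OC(=O)/C(OCc1ccccc1)=C(\OS(=O)(=O)C(F)(F)F)c1ccccc1
F2 | step 8 | tert-butyl (E)-3-[2-(allyloxy)-3,5-dimethoxyphenoxy]-2-(benzyloxy)-3-phenylprop-2-enoate | CC(C)(C)OC(=O)/C(OCc1ccccc1)=C(\Oc1cc(OC)cc(OC)c1OCC=C)c1ccccc1
F3 | step 8 | (E)-3-[2-(allyloxy)-3,5-dimethoxyphenoxy]-2-(benzyloxy)-3-phenylprop-2-enoic acid | OC(=O)/C(OCc1ccccc1)=C(\Oc1cc(OC)cc(OC)c1OCC=C)c1ccccc1
F4 | step 8 | 8-(allyloxy)-3-(benzyloxy)-5,7-dimethoxy-2-phenyl-4H-chromen-4-one | C=CCOc1c(OC)cc(OC)c2c(=O)c(OCc3ccccc3)c(-c3ccccc3)oc12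
F5 | step 8 | 3-(benzyloxy)-8-hydroxy-5,7-dimethoxy-2-phenyl-4H-chromen-4-one | COc1cc(OC)c2c(=O)c(OCc3ccccc3)c(-c3ccccc3)oc2c1O
F6 | step 9 | 3-(benzyloxy)-5-hydroxy-7-methoxy-4-oxo-2-phenyl-4H-chromen-8-yl butanoate | CCCC(=O)Oc1c(OC)cc(O)c2c(=O)c(OCc3ccccc3)c(-c3ccccc3)oc12
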